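**Strategy.** The 25-membered lactone ring is cut on both sides of its carbonyl carbon: C1, held between C2 and the ring oxygen on C24, is taken out as carbon monoxide. A single palladium-catalysed carbonylation then forms C1–C2 and C1–O together and closes the only ring of the molecule. Its substrate is an open C23 chain with an (E)-1-iodoalkene at one end (the future C2=C3) and a free primary alcohol at the other (the future C24–O). This iodo alcohol is reached without protecting groups in three steps from propargyl alcohol and 1-bromoicosane, and the macrocyclic E-enoate needs only saturation of C2=C3 to give the target.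

Key step: step 4

Remark: lactone numbering is used throughout (C1 = carbonyl carbon, C24 = carbon bound to the ring oxygen). The target has no stereocentre; the only stereochemical element on the way, the E alkene, is erased in the last step.

**Step 1**
Reactants: 1 prop-2-yn-1-ol (propargyl alcohol, slight excess); 2 1-bromoicosane
Product: 4 tricos-2-yn-1-ol, via dilithium 3-oxidoprop-1-yn-1-ide 3 (not isolated)
Conditions: n-BuLi (2.1 equiv), THF/HMPA, −78 → 0 °C; then 2, 0 °C → rt; H2O
Reagents that add atoms: none
Why: Alkylation of a propargyl alcohol dianion, in which the lithium acetylide carbon is far more nucleophilic than the lithium alkoxide, so the unhindered primary bromide should be displaced at carbon in an SN2 reaction once HMPA has loosened the aggregates, and the alcohol returns on aqueous quench.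

**Step 2**
Reactants: 4 tricos-2-yn-1-ol
Product: 6 tricos-22-yn-1-ol, via dipotassium 23-oxidotricos-1-yn-1-ide 5 (not isolated)
Conditions: KH (4 equiv), H2N(CH2)3NH2, rt; then 4 in THF, rt; H2O
Reagents that add atoms: none
Why: Alkyne zipper (base-mediated acetylene–allene isomerisation), in which potassium 3-aminopropylamide shuttles propargylic protons so that the triple bond walks along the unbranched chain away from the alkoxide end until the terminal acetylide forms irreversibly, which should draw all positional isomers to the chain end before the water quench.

**Step 3**
Reactants: 6 tricos-22-yn-1-ol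
Product: 8 (E)-23-iodotricos-22-en-1-ol, via O-zirconated (E)-alkenylzirconocene chloride 7 (not isolated)
Conditions: Cp2Zr(H)Cl (2.2 equiv), THF, rt, dark; then I2, 0 °C; aq. Na2S2O3
Reagents that add atoms: iodine, [I][I]
Why: Schwartz hydrozirconation followed by iodinolysis, in which the first equivalent of hydride converts the hydroxyl into its zirconium alkoxide, the second adds syn across the terminal alkyne with zirconium on the terminal carbon, and iodine cleaves the C–Zr bond with retention to give the E-1-iodoalkene, the alcohol being released on aqueous work-up.

**Step 4**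
Reactants: 8 (E)-23-iodotricos-22-en-1-ol; 9 carbon monoxide
Product: 12 (E)-tetracos-2-en-24-olide [(3E)-oxacyclopentacos-3-en-2-one], via alkenylpalladium iodide 10 (not isolated), via acylpalladium iodide 11 (not isolated)
Conditions: Pd(PPh3)4 (10 mol %), CO (1 atm), K2CO3 (3 equiv), toluene/DMF, 80 °C; 8 added by syringe pump over 12 h (final 2 mM)
Reagents that add atoms: none
Why: Zerovalent palladium inserts into the C23–I bond with retention to give alkenyl complex 10 of divalent palladium, and migratory insertion of coordinated CO turns it into acyl complex 11, which creates the C1–C2 bond of the lactone. The carbonate-assisted distal hydroxyl then attacks the acyl carbon (or exchanges for iodide on palladium before C–O reductive elimination), forming C1–O and returning zerovalent palladium. The closest known reaction type is the palladium-catalysed alkoxycarbonylation of alkenyl iodides in its intramolecular, macrolactonising form, established for ω-hydroxy alkenyl and aryl iodides. The single 25-membered ring is closed end to end by acyl substitution at C1 (25-exo-trig with respect to the acyl C–Pd bond), and the flexible polymethylene tether together with the s-trans E-enoate should leave it free of strain. No stereocentre arises, and the E geometry is carried through because oxidative addition and CO insertion both retain configuration at the sp2 carbon. The one selectivity required is ring closure over intermolecular esterification; it should be secured by syringe-pump addition into a CO-saturated catalyst solution, so that each acyl complex meets its own hydroxyl before another molecule, while the substrate offers only one C–I bond and one nucleophile.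

**Step 5**
Reactants: 12 (E)-tetracos-2-en-24-olide
Product: 13 24-tetracosanolide (oxacyclopentacosan-2-one)
Conditions: H2 (1 atm), 10% Pd/C, EtOAc, rt
Reagents that add atoms: none
Why: Heterogeneous catalytic hydrogenation, in which the conjugated disubstituted C2=C3 alkene should add hydrogen readily over Pd/C while the lactone, which has no benzylic or allylic C–O bond, stays untouched.

**Compound list**

1 | prop-2-yn-1-ol (propargyl alcohol) | C#CCO | starting material
2 | 1-bromoicosane | CCCCCCCCCCCCCCCCCCCCBr | starting material
3 | dilithium 3-oxidoprop-1-yn-1-ide (C,O-dilithiated propargyl alcohol) | [Li+].[Li+].[C-]#CC[O-] | intermediate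
4 | tricos-2-yn-1-ol | CCCCCCCCCCCCCCCCCCCCC#CCO | intermediate
5 | dipotassium 23-oxidotricos-1-yn-1-ide (acetylide alkoxide of 6) | [K+].[K+].[C-]#CCCCCCCCCCCCCCCCCCCCCC[O-] | intermediate
6 | tricos-22-yn-1-ol | C#CCCCCCCCCCCCCCCCCCCCCCO | intermediate
7 | [(E)-23-{[chlorobis(cyclopentadienyl)zirconio]oxy}tricos-1-en-1-yl]chlorobis(cyclopentadienyl)zirconium (cyclopentadienyl rings written as σ-bonded C5H5) | Cl[Zr](/C=C/CCCCCCCCCCCCCCCCCCCCCO[Zr](Cl)(C1C=CC=C1)C1C=CC=C1)(C1C=CC=C1)C1C=CC=C1 | intermediate
8 | (E)-23-iodotricos-22-en-1-ol | OCCCCCCCCCCCCCCCCCCCCC/C=C/I | intermediate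
9 | carbon monoxide | [C-]#[O+] | starting material
10 | trans-[(E)-23-hydroxytricos-1-en-1-yl]iodobis(triphenylphosphine)palladium (divalent palladium; phosphine donation written as P+/Pd−) | OCCCCCCCCCCCCCCCCCCCCC/C=C/[Pd-2](I)([P+](c1ccccc1)(c1ccccc1)c1ccccc1)[P+](c1ccccc1)(c1ccccc1)c1ccccc1 | intermediate
11 | trans-[(E)-24-hydroxytetracos-2-enoyl]iodobis(triphenylphosphine)palladium (divalent palladium) | OCCCCCCCCCCCCCCCCCCCCC/C=C/C(=O)[Pd-2](I)([P+](c1ccccc1)(c1ccccc1)c1ccccc1)[P+](c1ccccc1)(c1ccccc1)c1ccccc1 | intermediate
12 | (E)-tetracos-2-en-24-olide [(3E)-oxacyclopentacos-3-en-2-one] | O=C1/C=C/CCCCCCCCCCCCCCCCCCCCCO1 | intermediate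
13 | 24-tetracosanolide (oxacyclopentacosan-2-one) | O=C1CCCCCCCCCCCCCCCCCCCCCCCO1 | target

**Totals**

Total step count: 5. Longest linear sequence: 5 steps (1 or 2 → 4 → 6 → 8 → 12 → 13).

**Steps most likely to fail**

Step 2 is ranked below the three named here because 2-alkyn-1-ols are the standard substrates of the zipper isomerisation.

Step 4 (key step). The acylpalladium may be intercepted by the hydroxyl of a second molecule faster than by its own, so that linear and cyclic oligoesters grow instead of the monomeric ring. CO starvation may also let the catalyst collapse to palladium black and favour protodeiodination. The fallback closes the ring by classical carboxyl activation and brings in C1 as CO2. It sets out from alkyne 6. Double deprotonation with n-BuLi (THF, −78 °C) should give dilithium 23-oxidotricos-1-yn-1-ide F1, which is carboxylated with CO2 and acidified to 24-hydroxytetracos-2-ynoic acid F2. Hydrogenation over Pd/C saturates the triple bond to 24-hydroxytetracosanoic acid F3. Yamaguchi macrolactonisation (2,4,6-trichlorobenzoyl chloride, Et3N, THF, then slow addition to DMAP in refluxing toluene) passes through the mixed anhydride 24-hydroxytetracosanoic 2,4,6-trichlorobenzoic anhydride F4 and closes the same C1–O bond. The fallback comes back to the route at target 13.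

Step 1. The dilithiated propargyl alcohol aggregates and may stay largely out of solution, so that displacement on the waxy C20 bromide stalls and elimination or O-alkylation gains ground. The fallback masks the hydroxyl so that only a soluble monolithium acetylide is alkylated. It sets out from 1. DHP and PPTS in CH2Cl2 should give 2-(prop-2-yn-1-yloxy)oxane F5 (racemic acetal). n-BuLi (THF/HMPA, −78 °C) converts it into lithium 3-(oxan-2-yloxy)prop-1-yn-1-ide F6, which is alkylated with 2 to 2-(tricos-2-yn-1-yloxy)oxane F7. TsOH in MeOH removes the acetal, and the sequence comes back to the route at 4.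

Step 3. The free hydroxyl consumes hydride, and the zirconium alkoxide so formed may precipitate and leave the alkyne partly untouched. The alkenylzirconium may also be protonated before iodine is added, which would end in the terminal alkene. The fallback uses hydrometallation with boron in place of zirconium. It sets out from 6. Catecholborane (excess, THF, 70 °C) borylates the hydroxyl and adds syn across the alkyne to give the bis(catechol) ester 2-[(E)-23-(1,3,2-benzodioxaborol-2-yloxy)tricos-1-en-1-yl]-1,3,2-benzodioxaborole F8. Water hydrolyses both boron sites to (E)-(23-hydroxytricos-1-en-1-yl)boronic acid F9. Iododeboronation with NIS in MeCN/THF should replace boron by iodine with retention, and the fallback comes back to the route at 8.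

**Further compounds**

F1 | step 4 | dilithium 23-oxidotricos-1-yn-1-ide | [Li+].[Li+].[C-]#CCCCCCCCCCCCCCCCCCCCCC[O-]
F2 | step 4 | 24-hydroxytetracos-2-ynoic acid | OC(=O)C#CCCCCCCCCCCCCCCCCCCCCCO
F3 | step 4 | 24-hydroxytetracosanoic acid | OC(=O)CCCCCCCCCCCCCCCCCCCCCCCO
F4 | step 4 | 24-hydroxytetracosanoic 2,4,6-trichlorobenzoic anhydride | OCCCCCCCCCCCCCCCCCCCCCCCC(=O)OC(=O)c1c(Cl)cc(Cl)cc1Cl
F5 | step 1 | 2-(prop-2-yn-1-yloxy)oxane (racemic) | C#CCOC1CCCCO1
F6 | step 1 | lithium 3-(oxan-2-yloxy)prop-1-yn-1-ide (racemic) | [Li+].[C-]#CCOC1CCCCO1
F7 | step 1 | 2-(tricos-2-yn-1-yloxy)oxane (racemic) | CCCCCCCCCCCCCCCCCCCCC#CCOC1CCCCO1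
F8 | step 3 | 2-[(E)-23-(1,3,2-benzodioxaborol-2-yloxy)tricos-1-en-1-yl]-1,3,2-benzodioxaborole | c1ccc2OB(/C=C/CCCCCCCCCCCCCCCCCCCCCOB3Oc4ccccc4O3)Oc2c1
F9 | step 3 | (E)-(23-hydroxytricos-1-en-1-yl)boronic acid | OB(O)/C=C/CCCCCCCCCCCCCCCCCCCCCO
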